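Remark (assumption): (E)-sinapaldehyde 1 is taken as a purchasable compound. All tetralin-type compounds are numbered like the target: C1 aryl-bearing CH, C2 the CH carrying the carbinol carbon C9, C3 carrying the ester carbon C10, then C4, C4a, C5–C8, C8a. Ring A is the benzo ring, ring B the carbocycle C1–C4/C4a/C8a, ring C the pendant aryl group.

## Analysis of the target

Target 16 is a 1-aryl-1,2-dihydronaphthalene lignan. Ring A carries methoxy groups at C6 and C8, a free phenol at C7 and a hydrogen at C5. Ring B holds a C3=C4 double bond conjugated with ring A and with the methyl ester (C10) on C3; C1 carries ring C (4-hydroxy-3,5-dimethoxyphenyl) and C2 carries the hydroxymethyl carbon C9. The only stereocenters are the adjacent C1 (S) and C2 (R), with the aryl and hydroxymethyl groups trans. The molecule is fragile in several ways: loss of H-1 and H-2 would aromatize ring B and delete both stereocenters, H-1 is doubly benzylic and para to a free phenol, both syringyl phenols oxidize easily as phenoxides, and the C9 hydroxyl can close onto the C10 ester to give a fused butenolide. The difficulty is control, not size: two neighbouring stereocenters must be fixed in absolute terms, the alkene must be placed at C3=C4 without passing through C2, and rings A and C, which share one substitution pattern, must take different roles. The strategy reads C1–C2–C3 as a 1,3-dipole (cation at C1 stabilized by ring C, anion at C3 stabilized by two esters), i.e. a donor–acceptor cyclopropane. C4 with ring A is read as an aryl aldehyde whose ring carbon C8a, ortho to one methoxy group and para to the other, can close ring B onto C1.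

## Retrosynthetic reasoning

The last operations on 16 are deprotections. Putting a triisopropylsilyl group back on the ring C phenol gives 15; acylating the C9 hydroxyl (acetate) and the ring A phenol (pivalate) gives 13, with the mono-deacylated 14 between them. The three groups differ on purpose: the silyl ether keeps ring C a strong donor, the pivalate makes ring A the weaker donor, and the acetate silences the C9 oxygen. Forward, the two esters must be removed by base while only one phenoxide is exposed, and the silyl ether last under buffered conditions.

In 13 the C3=C4 bond beside a single ester is the retron of a β-acyloxy malonate. Adding a second methoxycarbonyl group at C3 and an acetoxy group at C4 leads to 11 and, one acylation earlier, to carbinol 10. The C3–ester bond is the one to cut because a quaternary C3 can eliminate only toward C4, so C2 is never enolized, and because the geminal diester is the acceptor that the ring-forming step needs. Forward, one ester must be excised by halide-induced demethylation and decarboxylation (through carboxylate 12), and the resulting C3 carbanion must expel the C4 acetate.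

Carbinol 10 is cut at C1–C8a and C3–C4. Cutting C1–C8a in the Friedel–Crafts sense and returning the C4 oxygen to C1 gives tetrahydrofuran 9, in which ring A is a plain aryl substituent on C4. Cutting C3–C4 and C1–O of 9 releases cyclopropane 6 and aldehyde 8. These are the two ring B bonds that join the C1–C2–C3 unit to the ring A/C4 unit, and C2, the only stereocenter that must be carried, lies on neither. The aldehyde oxygen serves three times: as the nucleophile that opens the cyclopropane, as the leaving group at C1, and as the handle for the alkene. What is gained is ring B, both of its new bonds and the C1 stereocenter in one operation from two fragments of similar size. Forward, a Lewis acid must open 6 at C1–C3 and join it to 8, and a stronger acid must then ionize C1–O (not C4–O) and let C8a close onto C1 trans to the C2 substituent.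

Cyclopropane 6 goes back through alcohol 5 to aldehyde 4. Compound 4 is cut at the two ring bonds of the malonate carbon (future C3–C1 and C3–C2), giving enal 2 and bromomalonate 3. This is where absolute configuration is best introduced: conjugate addition to the iminium ion of 2 fixes the aryl-bearing carbon, closure of the enamine places the formyl carbon trans to it, and that formyl carbon is already C9, one reduction from the target's oxidation level. Forward, an enantioselective Michael-initiated ring closure is required.

Enal 2 is the silyl ether of 1 and aldehyde 8 is the pivalate of 7. Both are one-step protections of commercial phenols, so the whole precursor stage is routine and the risk sits in the union of 6 and 8.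

## Alternatives that were turned down

Alternative 1: Ring B is cut at C2–C3 and C4–C4a, which unravels the dihydronaphthalene to propiolate A1, the ester of a 3,3-diarylallyl alcohol in which both aryl groups are the silylated syringyl ring. Forward, a cationic monovalent rhodium catalyst with an axially chiral bisphosphine would promote an intramolecular [4+2] cycloaddition between the alkyne and a diene made of the C1=C2 bond and the C8a=C4a bond of ring A. A hydrogen shift from C4a to C1 then restores ring A and gives lactone A2.
- For: it is the shortest plan and fully atom-economic, it needs no alkene-geometry control because the two aryl groups are identical, and it forms ring B and the C9/C10 functionality together. On step count it beats the chosen route.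
- Against: the cycloaddition must dearomatize ring A. The catalyst can influence only C2; C1 becomes stereogenic later, in a hydrogen shift that is not allowed as a concerted suprafacial process and so runs by proton transfer outside the chiral environment. Enantioselective cycloadditions with a vinylarene as the diene are not an established reaction class, so the absolute configuration would rest on untested induction. Such dihydronaphthalenes also tend to lose H-1 and H-2, and A2 locks C9 and C10 in a lactone that must be opened to the hydroxy methyl ester against the bias toward ring closure.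
- Comparison: the chosen route is a few steps longer, but it takes its absolute configuration from an established amine-catalysed cyclopropanation, asks only substrate-controlled diastereoselection of its key step, and keeps C9 (acetate) and C10 (methyl ester) apart throughout.

Alternative 2: Ring B is cut at C1–C2 and C3–C4. The diene is the hydroxy-o-quinodimethane formed by UV excitation of 2-benzylbenzaldehyde A3 (hydrogen transfer from the diarylmethane CH2 to the carbonyl oxygen). The dienophile is the chiral 5-alkoxybutenolide A4, and the endo adduct is A5.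
- For: the facial bias of such alkoxybutenolides and the endo rule are dependable, both ring bonds form in one concerted event, C4 arrives as a carbinol ready for elimination, and C10 is at the right oxidation level. In the predictability of the bond-forming event itself this plan is at least as strong as the chosen one.
- Against: endo addition of the (E,E)-dienol places the C1 aryl group cis to the C2 substituent, so C2 must later be epimerized through the C9 aldehyde. C9 emerges as an acetal that has to be unmasked and reduced while C10 is converted to the methyl ester. The auxiliary is stoichiometric. A3 needs a fully substituted ring A with ortho formyl and benzyl groups, which costs several steps of arene functionalization, and the photoreaction must work on a very electron-rich benzaldehyde.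
- Comparison: this plan would be clearly longer. The chosen route gives the trans C1/C2 relationship directly, has C9 at the alcohol oxidation level from the first C–C bond formation, and uses catalytic rather than stoichiometric chirality.

Alternative 3: The bonds cut are C1–ring C and C2–C3. Acrylate A6, a ring A cinnamate with a methyl pyruvate arm (C4, C3, C10) ortho to the acrylate, would take up the aryl group of boronic acid A7 at C1 under a rhodium/chiral diene catalyst with aqueous hydroxide. The rhodium enolate at C2 would then add to the ketone C3 and close ring B, giving hydroxy diester A8.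
- For: rhodium-catalysed asymmetric conjugate arylation is among the most reliable ways to set a diarylmethine center. In direct, catalyst-controlled setting of C1 this plan is stronger than the chosen one, which sets C1 by relay from C2. Ring C also enters late.
- Against: the β-aryl group of A6 is substituted at both ortho positions (C8 methoxy and the C4a arm), which twists and shields the acceptor. The arylpyruvate arm is strongly enolized toward ring A, is itself an acceptor for the arylrhodium species, and is exposed to aqueous hydroxide. In A8 the tertiary C3 hydroxyl must be eliminated toward C4, yet H-2, α to an ester, is the more acidic neighbour, so elimination toward C2 would erase that stereocenter. C9 also arrives as a tert-butyl ester that must be reduced beside the C10 methyl ester.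
- Comparison: the chosen route has no such regiochemical question, because C3 is quaternary when the alkene forms, and it never holds C9 and C10 at the same oxidation level.

Key step: step 6

## Route

Step 1
Reactants: 1 (E)-sinapaldehyde
Product: 2 (E)-3-[3,5-dimethoxy-4-(triisopropylsilyloxy)phenyl]prop-2-enal
Conditions: TIPSCl, imidazole, DMF, rt
Reagents that add atoms: triisopropylsilyl chloride, CC(C)[Si](Cl)(C(C)C)C(C)C
Why: Silyl ether formation on an acidic, flanked phenol under standard imidazole/DMF conditions. The triisopropylsilyl group is chosen because it tolerates amines, borohydride, acylation and brief contact with strong acid, and because it keeps ring C a strong donor.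

Step 2
Reactants: 2 (E)-3-[3,5-dimethoxy-4-(triisopropylsilyloxy)phenyl]prop-2-enal; 3 dimethyl bromomalonate
Product: 4 dimethyl (2S,3R)-2-[3,5-dimethoxy-4-(triisopropylsilyloxy)phenyl]-3-formylcyclopropane-1,1-dicarboxylate (aryl and formyl trans)
Conditions: (S)-α,α-diphenylprolinol trimethylsilyl ether (20 mol%), 2,6-lutidine, CH2Cl2, 0 °C → rt
Reagents that add atoms: none
Why: Michael-initiated ring closure under iminium–enamine catalysis: the diphenyl(silyloxy)methyl group of the catalyst blocks one face of the E-iminium ion of 2, so the bromomalonate anion should add to the Si face of the β-carbon (future C1), and the enamine then displaces bromide in a 3-exo-tet alkylation that places the formyl group trans to the aryl group. 2,6-Lutidine is the acid scavenger because stronger amine bases open the product ring.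

Step 3
Reactants: 4 dimethyl (2S,3R)-2-[3,5-dimethoxy-4-(triisopropylsilyloxy)phenyl]-3-formylcyclopropane-1,1-dicarboxylate
Product: 5 dimethyl (2S,3R)-2-[3,5-dimethoxy-4-(triisopropylsilyloxy)phenyl]-3-(hydroxymethyl)cyclopropane-1,1-dicarboxylate
Conditions: NaBH4, MeOH/CH2Cl2, −10 °C; aq. NH4Cl
Reagents that add atoms: none
Why: Chemoselective borohydride reduction of the aldehyde beside the malonate esters. The cold, short, near-neutral procedure is meant to keep the new alcohol from lactonizing onto the cis ester.

Step 4
Reactants: 5 dimethyl (2S,3R)-2-[3,5-dimethoxy-4-(triisopropylsilyloxy)phenyl]-3-(hydroxymethyl)cyclopropane-1,1-dicarboxylate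
Product: 6 dimethyl (2S,3R)-3-(acetoxymethyl)-2-[3,5-dimethoxy-4-(triisopropylsilyloxy)phenyl]cyclopropane-1,1-dicarboxylate
Conditions: Ac2O, pyridine, DMAP (cat.), CH2Cl2, 0 °C
Reagents that add atoms: acetic anhydride, CC(=O)OC(C)=O
Why: DMAP-catalysed acylation of a primary alcohol. The acetate removes the nucleophilic hydroxyl that could otherwise lactonize or intercept the benzylic cation in step 6.

Step 5
Reactants: 7 syringaldehyde
Product: 8 4-formyl-2,6-dimethoxyphenyl pivalate
Conditions: PivCl, Et3N, DMAP (cat.), CH2Cl2, 0 °C → rt
Reagents that add atoms: pivaloyl chloride, CC(C)(C)C(=O)Cl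
Why: Acylation of the phenol. The pivalate makes this ring a poorer cation-stabilizing group than the silyloxyaryl ring, and its bulk guards it against acyl transfer under the acids of step 6.

Step 6
Reactants: 6 dimethyl (2S,3R)-3-(acetoxymethyl)-2-[3,5-dimethoxy-4-(triisopropylsilyloxy)phenyl]cyclopropane-1,1-dicarboxylate; 8 4-formyl-2,6-dimethoxyphenyl pivalate
Product: 10 dimethyl (1S,2R)-2-(acetoxymethyl)-4-hydroxy-6,8-dimethoxy-7-(pivaloyloxy)-1-[3,5-dimethoxy-4-(triisopropylsilyloxy)phenyl]-1,2,3,4-tetrahydronaphthalene-3,3-dicarboxylate (both C4 epimers), via tetrahydrofuran diester 9 (not isolated)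
Conditions: 8 (1.2 equiv), Sc(OTf)3 (10 mol%), CH2Cl2, 0 °C → rt; then TfOH (20 mol%), −20 → 0 °C; Et3N quench
Reagents that add atoms: none
Why: Proposed new method: Sc(OTf)3 chelates the geminal diester of 6 and polarizes the C1–C3 bond, the carbonyl oxygen of 8 attacks the benzylic carbon C1 in an SN2-like opening, and the malonate carbon C3 then adds to the resulting oxocarbenium carbon C4 (5-endo-trig aldol-type closure), giving tetrahydrofuran 9; this stage is the known Lewis-acid [3+2] annulation of donor–acceptor cyclopropanes with aldehydes. TfOH then protonates the ring oxygen and re-ionizes C1–O to a para-silyloxybenzyl cation, which is captured by C8a of the aldehyde-derived ring in a 6-endo-trig Friedel–Crafts alkylation that closes ring B and leaves the oxygen as the C4 hydroxyl; the closest known reaction is the acid-induced reorganization of 2,5-diaryltetrahydrofuran lignans to 1-aryltetralins, and the new element is running both events in one flask on a 3,3-diester. C2 is carried unchanged from 6 because neither bond to it is broken. C1 passes through a planar cation and is re-formed under substrate control, the aryl group taking the pseudo-equatorial position anti to the C2 acetoxymethyl group in a half-chair transition state, while C4 forms as a mixture that step 8 erases. The step needs ionization at C1–O and not at C4–O, which the substrate secures because the silyloxyaryl ring stabilizes a C1 cation whereas C4 bears the less donating pivaloyloxyaryl ring and sits next to the electron-poor diester carbon. It also needs capture of the cation to outrun loss of H-2, which the intramolecular closure onto an arene position activated by an ortho and a para methoxy group in a non-basic medium should provide. The two ortho positions of the aldehyde-derived ring are equivalent, so the arylation has no regiochemical ambiguity.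

Step 7
Reactants: 10 dimethyl (1S,2R)-2-(acetoxymethyl)-4-hydroxy-6,8-dimethoxy-7-(pivaloyloxy)-1-[3,5-dimethoxy-4-(triisopropylsilyloxy)phenyl]-1,2,3,4-tetrahydronaphthalene-3,3-dicarboxylate
Product: 11 dimethyl (1S,2R)-4-acetoxy-2-(acetoxymethyl)-6,8-dimethoxy-7-(pivaloyloxy)-1-[3,5-dimethoxy-4-(triisopropylsilyloxy)phenyl]-1,2,3,4-tetrahydronaphthalene-3,3-dicarboxylate (both C4 epimers)
Conditions: Ac2O, pyridine, DMAP, CH2Cl2, 0 °C → rt
Reagents that add atoms: acetic anhydride, CC(=O)OC(C)=O
Why: Nucleophilic (DMAP) catalysis is needed for the neopentyl-type secondary carbinol, and the weakly basic medium should not provoke retro-aldol opening of the β-hydroxy diester. Any acetyl group that migrated from the C9 oxygen to the C4 oxygen in step 6 converges on the same diacetate.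

Step 8
Reactants: 11 dimethyl (1S,2R)-4-acetoxy-2-(acetoxymethyl)-6,8-dimethoxy-7-(pivaloyloxy)-1-[3,5-dimethoxy-4-(triisopropylsilyloxy)phenyl]-1,2,3,4-tetrahydronaphthalene-3,3-dicarboxylate
Product: 13 methyl (1S,2R)-2-(acetoxymethyl)-6,8-dimethoxy-7-(pivaloyloxy)-1-[3,5-dimethoxy-4-(triisopropylsilyloxy)phenyl]-1,2-dihydronaphthalene-3-carboxylate, via lithium carboxylate 12 (not isolated)
Conditions: LiCl, dry DMSO, 130 °C, argon
Reagents that add atoms: none
Why: Krapcho dealkoxycarbonylation: chloride attacks the methyl group of one malonate ester (SN2), carboxylate 12 loses CO2, and the C3 ester enolate expels the C4 acetate (E1cB), so both C4 epimers give the same C3=C4 enoate. C3 has no hydrogen and C2 is not deprotonated, so the alkene can form only toward C4 and C1 and C2 are untouched.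

Step 9
Reactants: 13 methyl (1S,2R)-2-(acetoxymethyl)-6,8-dimethoxy-7-(pivaloyloxy)-1-[3,5-dimethoxy-4-(triisopropylsilyloxy)phenyl]-1,2-dihydronaphthalene-3-carboxylate
Product: 15 methyl (1S,2R)-7-hydroxy-2-(hydroxymethyl)-6,8-dimethoxy-1-[3,5-dimethoxy-4-(triisopropylsilyloxy)phenyl]-1,2-dihydronaphthalene-3-carboxylate, via hydroxy pivalate 14 (not isolated)
Conditions: K2CO3, degassed MeOH, 0 °C → rt, argon; aq. NH4Cl
Reagents that add atoms: none
Why: Base-catalysed transesterification: methoxide removes the primary acetate first and then the aryl pivalate, whose phenoxide is a good leaving group, while methanolysis of the conjugated methyl ester is degenerate. The hindered aryl silyl ether should largely persist, and any of it that is cleaved gives 16 early and simply passes through step 10.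

Step 10
Reactants: 15 methyl (1S,2R)-7-hydroxy-2-(hydroxymethyl)-6,8-dimethoxy-1-[3,5-dimethoxy-4-(triisopropylsilyloxy)phenyl]-1,2-dihydronaphthalene-3-carboxylate
Product: 16 methyl (1S,2R)-7-hydroxy-1-(4-hydroxy-3,5-dimethoxyphenyl)-2-(hydroxymethyl)-6,8-dimethoxy-1,2-dihydronaphthalene-3-carboxylate
Conditions: TBAF, AcOH (1:1), THF, 0 °C → rt, argon
Reagents that add atoms: none
Why: Fluoride cleaves the aryl Si–O bond (strong Si–F bond, phenoxide leaving group). Acetic acid buffers the medium so that neither phenoxides nor the C9 alkoxide persist, which guards against air oxidation and against lactonization onto C10.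

## Compound list

1 | (E)-sinapaldehyde, (E)-3-(4-hydroxy-3,5-dimethoxyphenyl)prop-2-enal | COc1cc(/C=C/C=O)cc(OC)c1O | starting material
2 | (E)-3-[3,5-dimethoxy-4-(triisopropylsilyloxy)phenyl]prop-2-enal | COc1cc(/C=C/C=O)cc(OC)c1O[Si](C(C)C)(C(C)C)C(C)C | intermediate
3 | dimethyl bromomalonate | COC(=O)C(Br)C(=O)OC | starting material
4 | dimethyl (2S,3R)-2-[3,5-dimethoxy-4-(triisopropylsilyloxy)phenyl]-3-formylcyclopropane-1,1-dicarboxylate (trans) | COC(=O)C1(C(=O)OC)[C@H](c2cc(OC)c(O[Si](C(C)C)(C(C)C)C(C)C)c(OC)c2)[C@H]1C=O | intermediate
5 | dimethyl (2S,3R)-2-[3,5-dimethoxy-4-(triisopropylsilyloxy)phenyl]-3-(hydroxymethyl)cyclopropane-1,1-dicarboxylate | COC(=O)C1(C(=O)OC)[C@H](c2cc(OC)c(O[Si](C(C)C)(C(C)C)C(C)C)c(OC)c2)[C@H]1CO | intermediate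
6 | dimethyl (2S,3R)-3-(acetoxymethyl)-2-[3,5-dimethoxy-4-(triisopropylsilyloxy)phenyl]cyclopropane-1,1-dicarboxylate (aryl carbon = future C1, acetoxymethyl carbon = future C2, malonate carbon = future C3) | COC(=O)C1(C(=O)OC)[C@H](c2cc(OC)c(O[Si](C(C)C)(C(C)C)C(C)C)c(OC)c2)[C@H]1COC(C)=O | intermediate
7 | syringaldehyde, 4-hydroxy-3,5-dimethoxybenzaldehyde | COc1cc(C=O)cc(OC)c1O | starting material
8 | 4-formyl-2,6-dimethoxyphenyl pivalate | O=Cc1cc(OC)c(OC(=O)C(C)(C)C)c(OC)c1 | intermediate
9 | dimethyl (4R)-4-(acetoxymethyl)-2-[3,5-dimethoxy-4-(pivaloyloxy)phenyl]-5-[3,5-dimethoxy-4-(triisopropylsilyloxy)phenyl]tetrahydrofuran-3,3-dicarboxylate (acetoxymethyl carbon as in 6; the two carbons flanking oxygen as formed) | COC(=O)C1(C(=O)OC)C(c2cc(OC)c(OC(=O)C(C)(C)C)c(OC)c2)OC(c2cc(OC)c(O[Si](C(C)C)(C(C)C)C(C)C)c(OC)c2)[C@H]1COC(C)=O | intermediate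
10 | dimethyl (1S,2R)-2-(acetoxymethyl)-4-hydroxy-6,8-dimethoxy-7-(pivaloyloxy)-1-[3,5-dimethoxy-4-(triisopropylsilyloxy)phenyl]-1,2,3,4-tetrahydronaphthalene-3,3-dicarboxylate (C4 epimers) | COC(=O)C1(C(=O)OC)C(O)c2cc(OC)c(OC(=O)C(C)(C)C)c(OC)c2[C@H](c2cc(OC)c(O[Si](C(C)C)(C(C)C)C(C)C)c(OC)c2)[C@H]1COC(C)=O | intermediate
11 | dimethyl (1S,2R)-4-acetoxy-2-(acetoxymethyl)-6,8-dimethoxy-7-(pivaloyloxy)-1-[3,5-dimethoxy-4-(triisopropylsilyloxy)phenyl]-1,2,3,4-tetrahydronaphthalene-3,3-dicarboxylate (C4 epimers) | COC(=O)C1(C(=O)OC)C(OC(C)=O)c2cc(OC)c(OC(=O)C(C)(C)C)c(OC)c2[C@H](c2cc(OC)c(O[Si](C(C)C)(C(C)C)C(C)C)c(OC)c2)[C@H]1COC(C)=O | intermediate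
12 | lithium (1S,2R)-4-acetoxy-2-(acetoxymethyl)-3-(methoxycarbonyl)-6,8-dimethoxy-7-(pivaloyloxy)-1-[3,5-dimethoxy-4-(triisopropylsilyloxy)phenyl]-1,2,3,4-tetrahydronaphthalene-3-carboxylate (C3 and C4 mixtures) | [Li+].[O-]C(=O)C1(C(=O)OC)C(OC(C)=O)c2cc(OC)c(OC(=O)C(C)(C)C)c(OC)c2[C@H](c2cc(OC)c(O[Si](C(C)C)(C(C)C)C(C)C)c(OC)c2)[C@H]1COC(C)=O | intermediate
13 | methyl (1S,2R)-2-(acetoxymethyl)-6,8-dimethoxy-7-(pivaloyloxy)-1-[3,5-dimethoxy-4-(triisopropylsilyloxy)phenyl]-1,2-dihydronaphthalene-3-carboxylate | COC(=O)C1=Cc2cc(OC)c(OC(=O)C(C)(C)C)c(OC)c2[C@H](c2cc(OC)c(O[Si](C(C)C)(C(C)C)C(C)C)c(OC)c2)[C@H]1COC(C)=O | intermediate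
14 | methyl (1S,2R)-2-(hydroxymethyl)-6,8-dimethoxy-7-(pivaloyloxy)-1-[3,5-dimethoxy-4-(triisopropylsilyloxy)phenyl]-1,2-dihydronaphthalene-3-carboxylate | COC(=O)C1=Cc2cc(OC)c(OC(=O)C(C)(C)C)c(OC)c2[C@H](c2cc(OC)c(O[Si](C(C)C)(C(C)C)C(C)C)c(OC)c2)[C@H]1CO | intermediate
15 | methyl (1S,2R)-7-hydroxy-2-(hydroxymethyl)-6,8-dimethoxy-1-[3,5-dimethoxy-4-(triisopropylsilyloxy)phenyl]-1,2-dihydronaphthalene-3-carboxylate | COC(=O)C1=Cc2cc(OC)c(O)c(OC)c2[C@H](c2cc(OC)c(O[Si](C(C)C)(C(C)C)C(C)C)c(OC)c2)[C@H]1CO | intermediate
16 | methyl (1S,2R)-7-hydroxy-1-(4-hydroxy-3,5-dimethoxyphenyl)-2-(hydroxymethyl)-6,8-dimethoxy-1,2-dihydronaphthalene-3-carboxylate (aryl and hydroxymethyl trans) | COC(=O)C1=Cc2cc(OC)c(O)c(OC)c2[C@H](c2cc(OC)c(O)c(OC)c2)[C@H]1CO | target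

## Step count and least certain steps

Total: 10 steps (steps 1–4 to 6, step 5 to 8, steps 6–10 after the union). Longest linear sequence: 9 steps from 1 (steps 1, 2, 3, 4, 6, 7, 8, 9, 10).

Step 6 (key step, labelled as a proposed new method).
- Risk: the C2 configuration can be lost by proton loss next to the benzylic cation, either from the ring-opened zwitterion during annulation or from the C1 cation during reorganization, followed by reprotonation. The annulation may be sluggish because the pivaloyloxy aldehyde is a modest nucleophile, which leaves time for isomerization of the cyclopropane. The aryl silyl ether may be cleaved by acid, and surplus aldehyde may react intermolecularly with the electron-rich rings once TfOH is present.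
- Fallback (from 6 and 8, returning at 10): the two events are run as two separate, individually established reactions. The annulation is carried out alone with Sn(OTf)2 (or Sc(OTf)3) in CH2Cl2 and tetrahydrofuran 9 is isolated and purified, which removes surplus 8 and the Lewis acid before any strong acid is present. Purified 9 is then rearranged in a second flask under the documented tetrahydrofuran-to-aryltetralin conditions (BF3·OEt2 or a sub-stoichiometric Brønsted acid at low temperature), where acid, solvent and temperature can be chosen without regard to the annulation. No compound outside the list arises (F0: no new compound).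

Step 2.
- Risk: conjugate addition may be slow, since the para-silyloxy group makes the iminium ion a weak acceptor. Prolonged contact with amine can then open the donor–acceptor cyclopropane aldehyde and erode enantiopurity by retro-Michael and re-addition, and facial selectivity may be insufficient.
- Fallback (from 2 and 3, returning at 6): asymmetric induction is replaced by resolution. The ring is built with pyrrolidine (20 mol%) and 2,6-lutidine to give the racemic trans-formylcyclopropane F1. NaBH4 reduction gives the racemic alcohol F2. Enantioselective acetylation with vinyl acetate and an immobilized lipase (Candida antarctica lipase B or Burkholderia cepacia lipase, to be screened), stopped at partial conversion, separates the enantiomers. If the enzyme acetylates the (2S,3R)-alcohol, acetate 6 results directly and the antipodal alcohol F3 is left behind. If it prefers the other enantiomer, the unreacted alcohol is 5, which re-enters at step 4, and the antipodal acetate F4 is discarded.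

Step 8.
- Risk: every enolate eliminates at once, so the sensitive 1,2-dihydronaphthalene is held at 130 °C in the presence of halide. There it may lose the aryl silyl ether or the aryl ester, suffer slow demethylation of the remaining conjugated ester, or aromatize if air is admitted.
- Fallback (from 10, returning at 13): the order of events is changed so that the hot step acts on a saturated tetralin. Carbinol 10 is dealkoxycarbonylated directly (LiCl, H2O, DMSO, 130 °C) to the β-hydroxy monoester F5, a mixture at C3 and C4; any 13 formed by direct dehydration is kept. F5 is converted to its mesylate F6 (MsCl, Et3N, CH2Cl2, 0 °C) and eliminated with DBU at room temperature to 13. This also bypasses step 7. Its own weak point is reversible retro-aldol opening of 10 in the mildly basic medium.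

Step 9.
- Risk: once the C9 hydroxyl is free, transesterification onto C10 (lactonization) can compete with the slow methanolysis of the doubly ortho-substituted aryl pivalate, and the phenoxide can oxidize if oxygen is present.
- Fallback (from 13, returning at 15): if ring closure cannot be suppressed it is driven to completion and then reversed irreversibly. Prolonged K2CO3/MeOH converts all material to the fused lactone F7 (ring A phenol free, C9–O–C10 closed, silyl ether retained). LiOH in THF/H2O at 0 °C opens the lactone as the carboxylate, and careful acidification with dilute HCl at 0 °C gives hydroxy acid F8. F8 is esterified at once, on the carboxyl group only, with trimethylsilyldiazomethane in MeOH/toluene to give 15.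

## Further compounds

F0 | step 6 | none | none
F1 | step 2 | racemic dimethyl trans-2-[3,5-dimethoxy-4-(triisopropylsilyloxy)phenyl]-3-formylcyclopropane-1,1-dicarboxylate (both enantiomers shown) | COC(=O)C1(C(=O)OC)[C@H](c2cc(OC)c(O[Si](C(C)C)(C(C)C)C(C)C)c(OC)c2)[C@H]1C=O.COC(=O)C1(C(=O)OC)[C@@H](c2cc(OC)c(O[Si](C(C)C)(C(C)C)C(C)C)c(OC)c2)[C@@H]1C=O
F2 | step 2 | racemic dimethyl trans-2-[3,5-dimethoxy-4-(triisopropylsilyloxy)phenyl]-3-(hydroxymethyl)cyclopropane-1,1-dicarboxylate (both enantiomers shown) | COC(=O)C1(C(=O)OC)[C@H](c2cc(OC)c(O[Si](C(C)C)(C(C)C)C(C)C)c(OC)c2)[C@H]1CO.COC(=O)C1(C(=O)OC)[C@@H](c2cc(OC)c(O[Si](C(C)C)(C(C)C)C(C)C)c(OC)c2)[C@@H]1CO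
F3 | step 2 | dimethyl (2R,3S)-2-[3,5-dimethoxy-4-(triisopropylsilyloxy)phenyl]-3-(hydroxymethyl)cyclopropane-1,1-dicarboxylate (enantiomer of 5) | COC(=O)C1(C(=O)OC)[C@@H](c2cc(OC)c(O[Si](C(C)C)(C(C)C)C(C)C)c(OC)c2)[C@@H]1CO
F4 | step 2 | dimethyl (2R,3S)-3-(acetoxymethyl)-2-[3,5-dimethoxy-4-(triisopropylsilyloxy)phenyl]cyclopropane-1,1-dicarboxylate (enantiomer of 6) | COC(=O)C1(C(=O)OC)[C@@H](c2cc(OC)c(O[Si](C(C)C)(C(C)C)C(C)C)c(OC)c2)[C@@H]1COC(C)=O
F5 | step 8 | methyl (1S,2R)-2-(acetoxymethyl)-4-hydroxy-6,8-dimethoxy-7-(pivaloyloxy)-1-[3,5-dimethoxy-4-(triisopropylsilyloxy)phenyl]-1,2,3,4-tetrahydronaphthalene-3-carboxylate (C3 and C4 mixtures) | COC(=O)C1C(O)c2cc(OC)c(OC(=O)C(C)(C)C)c(OC)c2[C@H](c2cc(OC)c(O[Si](C(C)C)(C(C)C)C(C)C)c(OC)c2)[C@H]1COC(C)=O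
F6 | step 8 | methyl (1S,2R)-2-(acetoxymethyl)-4-(methanesulfonyloxy)-6,8-dimethoxy-7-(pivaloyloxy)-1-[3,5-dimethoxy-4-(triisopropylsilyloxy)phenyl]-1,2,3,4-tetrahydronaphthalene-3-carboxylate (C3 and C4 mixtures) | COC(=O)C1C(OS(C)(=O)=O)c2cc(OC)c(OC(=O)C(C)(C)C)c(OC)c2[C@H](c2cc(OC)c(O[Si](C(C)C)(C(C)C)C(C)C)c(OC)c2)[C@H]1COC(C)=O
F7 | step 9 | fused C9–O–C10 lactone of 15: trans-1-aryl-1,2-dihydronaphthalene butenolide with free C7 phenol and silylated ring C, C1 and C2 as in the target | O=C1OC[C@H]2C1=Cc1cc(OC)c(O)c(OC)c1[C@@H]2c1cc(OC)c(O[Si](C(C)C)(C(C)C)C(C)C)c(OC)c1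
F8 | step 9 | (1S,2R)-7-hydroxy-2-(hydroxymethyl)-6,8-dimethoxy-1-[3,5-dimethoxy-4-(triisopropylsilyloxy)phenyl]-1,2-dihydronaphthalene-3-carboxylic acid | OC(=O)C1=Cc2cc(OC)c(O)c(OC)c2[C@H](c2cc(OC)c(O[Si](C(C)C)(C(C)C)C(C)C)c(OC)c2)[C@H]1CO
A1 | alternative 1 | 3,3-bis[3,5-dimethoxy-4-(triisopropylsilyloxy)phenyl]allyl propiolate | C#CC(=O)OCC=C(c1cc(OC)c(O[Si](C(C)C)(C(C)C)C(C)C)c(OC)c1)c1cc(OC)c(O[Si](C(C)C)(C(C)C)C(C)C)c(OC)c1
A2 | alternative 1 | trans-1-aryl-1,2-dihydronaphthalene fused C9–O–C10 lactone, bis(triisopropylsilyl) ether | O=C1OC[C@H]2C1=Cc1cc(OC)c(O[Si](C(C)C)(C(C)C)C(C)C)c(OC)c1[C@@H]2c1cc(OC)c(O[Si](C(C)C)(C(C)C)C(C)C)c(OC)c1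
A3 | alternative 2 | 3,5-dimethoxy-2-[3,5-dimethoxy-4-(methoxymethoxy)benzyl]-4-(methoxymethoxy)benzaldehyde | O=Cc1cc(OC)c(OCOC)c(OC)c1Cc1cc(OC)c(OCOC)c(OC)c1
A4 | alternative 2 | enantiopure 5-(menthyloxy)furan-2(5H)-one | O=C1C=C[C@@H](O[C@H]2C[C@@H](C)CC[C@@H]2C(C)C)O1
A5 | alternative 2 | endo cycloadduct, 1-aryl-4-hydroxytetralin fused to the menthyloxy lactone (C1 aryl cis to C2) | O=C1O[C@H](O[C@H]3C[C@@H](C)CC[C@@H]3C(C)C)[C@@H]2[C@H]1[C@H](O)c1cc(OC)c(OCOC)c(OC)c1[C@@H]2c1cc(OC)c(OCOC)c(OC)c1
A6 | alternative 3 | tert-butyl (E)-3-[2-(3-methoxy-2,3-dioxopropyl)-4,6-dimethoxy-5-(methoxymethoxy)phenyl]acrylate | COC(=O)C(=O)Cc1cc(OC)c(OCOC)c(OC)c1/C=C/C(=O)OC(C)(C)C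
A7 | alternative 3 | [3,5-dimethoxy-4-(methoxymethoxy)phenyl]boronic acid | OB(O)c1cc(OC)c(OCOC)c(OC)c1
A8 | alternative 3 | 1-aryl-3-hydroxytetralin 2-tert-butyl 3-methyl diester | COC(=O)[C@]1(O)Cc2cc(OC)c(OCOC)c(OC)c2[C@H](c2cc(OC)c(OCOC)c(OC)c2)[C@H]1C(=O)OC(C)(C)C
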